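**Plan**

1. Locants: ring A is the 3-hydroxy-5-alkylphenyl ring; ring B is the 3,5-dihydroxy-4-aryloxyphenyl ring, whose C1 bears the chain; the chain runs from C1' (carbinol) to C14' (benzylic CH2 on ring A).
2. Retrosynthetic cuts, in order: the three O–Si bonds; the helper alkene C2'=C3' (removed by H2); the ring bond C1'–C2', which opens the 22-membered ring to an ω-alkynyl aryl aldehyde; the C14'–ring A bond (Negishi); the C8'=C9' alkene (Wittig); the ether O–C bond to ring A (Chan–Lam).
3. Enabling feature: C1' sits on C1 of ring B between two ortho C–H positions, so at the aldehyde level it is an unhindered, non-enolisable ArCHO. C2' and C3' are unbranched CH2 groups, so they can enter as a terminal alkyne that becomes an (E)-alkenylzinc; the alkene this leaves is allylic to the new OH and can be hydrogenated under hydroxyl direction while C8'=C9' stays.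
4. Forward order: rings A and B are joined first as the diaryl ether, OMe is exchanged for OTBS, the C2'–C14' chain is attached to ring A, and the only ring made in the route (22-membered) is closed last at C1'–C2'.
5. Stereochemistry: C1' (R) comes from catalyst control by (+)-DAIB in the ring-closing alkenylzinc addition; (Z)-C8'=C9' comes from a salt-free Wittig reaction.

Key step: step 9

Remark: the facial sense of (+)-DAIB is assigned by analogy with the known behaviour of (−)-DAIB toward benzaldehyde (Si-face delivery); should the alkenyl transfer show the opposite sense, (−)-DAIB is used instead.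

**Step 1**
Reactants: 1 syringaldehyde (4-hydroxy-3,5-dimethoxybenzaldehyde); 2 (3-bromo-5-methoxyphenyl)boronic acid
Product: 3 4-(3-bromo-5-methoxyphenoxy)-3,5-dimethoxybenzaldehyde
Conditions: Cu(OAc)2 (1.0 equiv), pyridine (5 equiv), 4 Å MS, CH2Cl2, dry air, rt
Reagents that add atoms: none
Why: Chan–Lam coupling, the oxidative copper-mediated O-arylation with an arylboronic acid, runs at room temperature, accepts phenols flanked by two ortho substituents and tolerates both the aldehyde and the aryl bromide, so the hindered C4–O bond of ring B is made while the bromide needed in step 8 is kept.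

**Step 2**
Reactants: 3 4-(3-bromo-5-methoxyphenoxy)-3,5-dimethoxybenzaldehyde
Product: 4 4-(3-bromo-5-hydroxyphenoxy)-3,5-dihydroxybenzaldehyde
Conditions: BBr3 (4 equiv), CH2Cl2, −78 °C to rt; then ice-water
Reagents that add atoms: none
Why: Lewis-acid cleavage of aryl methyl ethers by BBr3 removes all three methyl groups at a stage where the remaining functions (diaryl ether, aryl bromide, aryl aldehyde) are inert to it, so the phenols can be re-protected with fluoride-labile groups.

**Step 3**
Reactants: 4 4-(3-bromo-5-hydroxyphenoxy)-3,5-dihydroxybenzaldehyde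
Product: 5 4-[3-bromo-5-(tert-butyldimethylsilyloxy)phenoxy]-3,5-bis(tert-butyldimethylsilyloxy)benzaldehyde
Conditions: TBSCl (3.6 equiv), imidazole (7 equiv), DMF, rt
Reagents that add atoms: tert-butyldimethylsilyl chloride, CC(C)(C)[Si](C)(C)Cl
Why: Silylation of phenols with TBSCl and imidazole gives aryl silyl ethers that survive organozinc, borane and hydrogenation conditions and are removed at the end by fluoride without the acid that the benzylic alcohol would not tolerate.

**Step 4**
Reactants: 6 6-bromohexan-1-ol
Product: 7 (6-hydroxyhexyl)triphenylphosphonium bromide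
Conditions: PPh3 (1.05 equiv), MeCN, reflux
Reagents that add atoms: triphenylphosphine, c1ccc(cc1)P(c1ccccc1)c1ccccc1
Why: SN2 quaternisation of triphenylphosphine by a primary alkyl bromide is the standard entry to Wittig salts and leaves the free hydroxyl untouched.

**Step 5**
Reactants: 8 hept-6-yn-1-ol
Product: 9 hept-6-ynal
Conditions: PhI(OAc)2 (1.1 equiv), TEMPO (10 mol%), CH2Cl2, rt
Reagents that add atoms: none
Why: TEMPO-catalysed (oxoammonium) oxidation with PhI(OAc)2 stops at the aldehyde and does not touch the terminal alkyne.

**Step 6**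
Reactants: 7 (6-hydroxyhexyl)triphenylphosphonium bromide; 9 hept-6-ynal
Product: 11 (Z)-tridec-6-en-12-yn-1-ol, via sodium oxido ylide 10 (not isolated)
Conditions: NaN(SiMe3)2 (2.05 equiv), THF, −78 to 0 °C; then 9, −78 °C to rt; H2O work-up
Reagents that add atoms: none
Why: Wittig olefination with a non-stabilised ylide under lithium-free conditions gives the (Z)-alkene (the later C8'=C9') through kinetically controlled formation of the cis-oxaphosphetane, the second equivalent of base holding the hydroxyl as its alkoxide.

**Step 7**
Reactants: 11 (Z)-tridec-6-en-12-yn-1-ol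
Product: 12 (Z)-13-iodotridec-7-en-1-yne
Conditions: I2 (1.2 equiv), PPh3 (1.2 equiv), imidazole (1.5 equiv), CH2Cl2, 0 °C to rt
Reagents that add atoms: iodine, II
Why: Appel-type iodination converts the primary alcohol into the iodide by SN2 displacement of an alkoxyphosphonium ion under neutral conditions that affect neither the (Z)-alkene nor the terminal alkyne.

**Step 8**
Reactants: 12 (Z)-13-iodotridec-7-en-1-yne; 5 4-[3-bromo-5-(tert-butyldimethylsilyloxy)phenoxy]-3,5-bis(tert-butyldimethylsilyloxy)benzaldehyde
Product: 14 3,5-bis(tert-butyldimethylsilyloxy)-4-{3-(tert-butyldimethylsilyloxy)-5-[(6Z)-tridec-6-en-12-yn-1-yl]phenoxy}benzaldehyde, via alkylzinc iodide 13 (not isolated)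
Conditions: Zn dust (1.5 equiv, activated with BrCH2CH2Br/Me3SiCl), LiCl (1.5 equiv), THF, 25–40 °C; then 5 (0.85 equiv), Pd(OAc)2 (2 mol%), SPhos (4 mol%), THF, rt
Reagents that add atoms: none
Why: Negishi coupling works here because a primary alkylzinc iodide is neither basic enough to deprotonate the 1-alkyne nor nucleophilic enough to add to the aryl aldehyde, yet it transmetalates readily to the arylpalladium bromide and reductive elimination outruns β-hydride elimination with the biarylphosphine ligand, so the C14'–ring A bond forms with every function of the cyclisation precursor already in place.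

**Step 9**
Reactants: 14 3,5-bis(tert-butyldimethylsilyloxy)-4-{3-(tert-butyldimethylsilyloxy)-5-[(6Z)-tridec-6-en-12-yn-1-yl]phenoxy}benzaldehyde
Product: 17 tris-TBS (1'R,2'E,8'Z)-macrocyclic allylic alcohol (22-membered ring; OH at C1'), via alkenyl(dicyclohexyl)borane 15 (not isolated), via alkenyl(ethyl)zinc 16 (not isolated)
Conditions: BH3·SMe2 (1.05 equiv), cyclohexene (2.1 equiv), hexane, 0 °C (gives Cy2BH); 14, 0 °C to rt, 1 h; then syringe-pump addition (6 h) to Et2Zn (2 equiv), (+)-DAIB (5 mol%), hexane, 0 °C, final 2 mM; pH 7 aqueous work-up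
Reagents that add atoms: none
Why: Dicyclohexylborane adds syn and anti-Markovnikov to the terminal C2'≡C3' alkyne much faster than it reduces the aryl aldehyde or attacks the internal (Z)-alkene, giving the (E)-alkenylborane 15, and boron-to-zinc exchange with Et2Zn gives the alkenyl(ethyl)zinc 16, which transfers its sp2 carbon in preference to ethyl to the aldehyde inside a zinc aminoalkoxide complex of DAIB. The closest known reaction type is the amino-alcohol-catalysed enantioselective addition of alkenylzinc reagents to aldehydes, including its use to close macrocyclic (E)-allylic alcohols from ω-alkynals. The 22-membered ring closes in the 22-exo-trig mode by 1,2-addition to the carbonyl carbon C1'. The new stereocenter C1' is set by the catalyst: (−)-DAIB delivers carbon to the Si face of aryl aldehydes, so the (2R)-(+)-antipode should deliver C2' to the Re face and give (R), a descriptor that is unchanged by the later saturation because ring B outranks C2' in both compounds; the (E) geometry of C2'=C3' follows from syn hydroboration. The step needs ring closure to beat oligomerisation, which slow addition into a dilute Et2Zn/DAIB solution secures, and it needs a clean electrophile, which the non-enolisable formyl group on ring B with hydrogen at both ortho positions provides.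

**Step 10**
Reactants: 17 tris-TBS (1'R,2'E,8'Z)-macrocyclic allylic alcohol
Product: 18 tris-TBS ether of the target, (1'R,8'Z)
Conditions: Ru(OAc)2(rac-BINAP) (2 mol%), H2 (4 atm), MeOH/CH2Cl2 5:1, 25 °C
Reagents that add atoms: none
Why: Hydroxyl-directed hydrogenation with a ruthenium diphosphine dicarboxylate, a catalyst class that reduces allylic alcohols through a ruthenium alkoxide and leaves unfunctionalised alkenes alone, should saturate C2'=C3' and spare the remote (Z)-C8'=C9' bond; no stereocenter is created, racemic BINAP ensures that the catalyst enantiomer matched to the substrate is present, and C1' stays (R).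

**Step 11**
Reactants: 18 tris-TBS ether of the target, (1'R,8'Z)
Product: 19 CNP0316989.2, the (1'R,8'Z)-macrocyclic triphenol
Conditions: TBAF (3.6 equiv), AcOH (3.6 equiv), THF, 0 °C
Reagents that add atoms: none
Why: Fluoride-mediated cleavage of the three aryl silyl ethers under acetic acid buffering frees the phenols without acid or base strong enough to ionise the benzylic alcohol or isomerise the (Z)-alkene, and gives the target.

**Compound list**

1 | syringaldehyde (4-hydroxy-3,5-dimethoxybenzaldehyde) | COc1cc(C=O)cc(OC)c1O | starting material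
2 | (3-bromo-5-methoxyphenyl)boronic acid | COc1cc(Br)cc(c1)B(O)O | starting material
3 | 4-(3-bromo-5-methoxyphenoxy)-3,5-dimethoxybenzaldehyde | COc1cc(C=O)cc(OC)c1Oc1cc(Br)cc(OC)c1 | intermediate
4 | 4-(3-bromo-5-hydroxyphenoxy)-3,5-dihydroxybenzaldehyde | O=Cc1cc(O)c(Oc2cc(O)cc(Br)c2)c(O)c1 | intermediate
5 | 4-[3-bromo-5-(tert-butyldimethylsilyloxy)phenoxy]-3,5-bis(tert-butyldimethylsilyloxy)benzaldehyde | O=Cc1cc(O[Si](C)(C)C(C)(C)C)c(Oc2cc(O[Si](C)(C)C(C)(C)C)cc(Br)c2)c(O[Si](C)(C)C(C)(C)C)c1 | intermediate
6 | 6-bromohexan-1-ol | OCCCCCCBr | starting material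
7 | (6-hydroxyhexyl)triphenylphosphonium bromide | [Br-].OCCCCCC[P+](c1ccccc1)(c1ccccc1)c1ccccc1 | intermediate
8 | hept-6-yn-1-ol | OCCCCCC#C | starting material
9 | hept-6-ynal | O=CCCCCC#C | intermediate
10 | sodium 6-(triphenylphosphoranylidene)hexan-1-olate (oxido ylide, not isolated) | [Na+].[O-]CCCCCC=P(c1ccccc1)(c1ccccc1)c1ccccc1 | intermediate
11 | (Z)-tridec-6-en-12-yn-1-ol | OCCCCC/C=C\CCCCC#C | intermediate
12 | (Z)-13-iodotridec-7-en-1-yne | C#CCCCC/C=C\CCCCCI | intermediate
13 | [(Z)-tridec-6-en-12-yn-1-yl]zinc iodide (LiCl-complexed, not isolated) | C#CCCCC/C=C\CCCCC[Zn]I | intermediate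
14 | 3,5-bis(tert-butyldimethylsilyloxy)-4-{3-(tert-butyldimethylsilyloxy)-5-[(6Z)-tridec-6-en-12-yn-1-yl]phenoxy}benzaldehyde | C#CCCCC/C=C\CCCCCc1cc(O[Si](C)(C)C(C)(C)C)cc(Oc2c(O[Si](C)(C)C(C)(C)C)cc(C=O)cc2O[Si](C)(C)C(C)(C)C)c1 | intermediate
15 | (E)-alkenyl(dicyclohexyl)borane from 14 (boron on C2', not isolated) | C1CCCCC1B(C1CCCCC1)/C=C/CCCC/C=C\CCCCCc1cc(O[Si](C)(C)C(C)(C)C)cc(Oc2c(O[Si](C)(C)C(C)(C)C)cc(C=O)cc2O[Si](C)(C)C(C)(C)C)c1 | intermediate
16 | (E)-alkenyl(ethyl)zinc from 15 (zinc on C2', not isolated) | CC[Zn]/C=C/CCCC/C=C\CCCCCc1cc(O[Si](C)(C)C(C)(C)C)cc(Oc2c(O[Si](C)(C)C(C)(C)C)cc(C=O)cc2O[Si](C)(C)C(C)(C)C)c1 | intermediate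
17 | tris-TBS (1'R,2'E,8'Z)-macrocyclic allylic alcohol (22-membered ring, free OH at C1', all three phenols as TBS ethers) | CC(C)(C)[Si](C)(C)Oc1cc2cc(c1)Oc1c(O[Si](C)(C)C(C)(C)C)cc(cc1O[Si](C)(C)C(C)(C)C)[C@H](O)/C=C/CCCC/C=C\CCCCC2 | intermediate
18 | tris-TBS ether of the target, (1'R,8'Z) | CC(C)(C)[Si](C)(C)Oc1cc2cc(c1)Oc1c(O[Si](C)(C)C(C)(C)C)cc(cc1O[Si](C)(C)C(C)(C)C)[C@H](O)CCCCCC/C=C\CCCCC2 | intermediate
19 | CNP0316989.2, (1'R,8'Z)-macrocyclic triphenol | Oc1cc2cc(c1)Oc1c(O)cc(cc1O)[C@H](O)CCCCCC/C=C\CCCCC2 | target

**Step count and risks**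

Total step count: 11. Longest linear sequence: 7 steps (1, 2, 3, 8, 9, 10, 11; the chain branch 4, 6, 7, 8, 9, 10, 11 is equally long).

The three steps most likely to fail:

Step 9 (macrocyclisation). Intermolecular addition may outrun ring closure and give oligomers, the borane may reduce the aldehyde before the alkyne has been consumed, or the facial selectivity of the alkenyl transfer may erode. Fallback: setting out from 14, a zerovalent-nickel-catalysed reductive alkyne–aldehyde macrocyclisation (Ni(cod)2, IMes·HCl, KOtBu, Et3SiH, THF, slow addition) closes the same C1'–C2' bond through an oxanickelacycle, without borane or organozinc, and should give the racemic macrocyclic (E)-allylic triethylsilyl ether F1. AcOH/THF/H2O then frees the racemic macrocyclic allylic alcohol F2 while the aryl silyl ethers stay. F2 is isomerised to the macrocyclic aryl ketone F3 and reduced enantioselectively exactly as in the fallback to step 10, so this fallback comes back to the route at 18.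

Step 10 (directed hydrogenation). Chemoselectivity may be lost through hydrogenation or Z/E isomerisation of the remote alkene, or the reduction of the allylic alkene may stall. Fallback: setting out from 17, redox isomerisation of the allylic alcohol (CpRu(PPh3)2Cl 5 mol%, Et3NHPF6 10 mol%, dioxane, 90 °C) is an internal 1,3-hydrogen shift that only an alkene next to a carbinol can undergo, and should give the saturated macrocyclic aryl ketone F3 with the (Z)-alkene untouched. Asymmetric transfer hydrogenation (RuCl(p-cymene)[(R,R)-TsDPEN], HCO2H/Et3N 5:2, 30 °C) then sets C1' as (R) again, the aryl group acting as the large substituent, and the fallback comes back to the route at 18.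

Step 1 (diaryl ether). O-arylation of the hindered, electron-poor phenol may be sluggish while the boronic acid is lost to protodeboronation and homocoupling. Fallback: setting out from 1, an Ullmann-type etherification with 1-bromo-3-iodo-5-methoxybenzene (copper iodide CuI 10 mol%, picolinic acid 20 mol%, K3PO4, DMSO, 90 °C) uses an aryl iodide electrophile in a redox-neutral monovalent-copper cycle in place of the oxidative boronic acid coupling. The C–I bond reacts before the C–Br bond, the fallback comes back to the route at 3, and no new compound arises (F0).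

**Further compounds**

F1 | step 9 | racemic macrocyclic (E)-allylic triethylsilyl ether (tris-TBS, 2'E,8'Z) | CC(C)(C)[Si](C)(C)Oc1cc2cc(c1)Oc1c(O[Si](C)(C)C(C)(C)C)cc(cc1O[Si](C)(C)C(C)(C)C)C(O[Si](CC)(CC)CC)/C=C/CCCC/C=C\CCCCC2
F2 | step 9 | racemic macrocyclic allylic alcohol (racemate of 17) | CC(C)(C)[Si](C)(C)Oc1cc2cc(c1)Oc1c(O[Si](C)(C)C(C)(C)C)cc(cc1O[Si](C)(C)C(C)(C)C)C(O)/C=C/CCCC/C=C\CCCCC2
F3 | step 10 | macrocyclic aryl ketone (tris-TBS, C1' carbonyl, 8'Z) | CC(C)(C)[Si](C)(C)Oc1cc2cc(c1)Oc1c(O[Si](C)(C)C(C)(C)C)cc(cc1O[Si](C)(C)C(C)(C)C)C(=O)CCCCCC/C=C\CCCCC2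
F0 | step 1 | none | none
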